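Everything rests on closing the 1,4-dioxin ring last: the phenol oxygen of ring B is joined to C2 of ring C, the central benzene of the dibenzofuran. C2–H lies between the C1 aryl ether carbon and the C3 methoxy carbon and is para to the furan-oxygen carbon C4a, so anodic oxidation should replace this one C–H by a C–O bond and form the pentacyclic core in a single operation. The precursor is a 2-aryloxyphenol: a pentaoxygenated ring B with a free phenol, a benzyl ether standing in for ring A, and an ether bridge to C1 of 3,7,9-trimethoxydibenzofuran. Ring A is attached afterwards and all methyl ethers are cleaved last.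

Key step: step 11

Remark: ring A is the 3,5-dioxygenated phenoxy ring, ring B the benzene of the dioxin that carries ring A, ring C the benzene shared by dioxin and furan, ring D the outer benzene of the dibenzofuran; rings C and D carry dibenzofuran numbering; compounds 1, 5, 6 and 19 are assumed to be purchasable; no compound in the route has a stereocentre.

Step 1
Reactants: 1 2,4-dimethoxyphenol
Product: 2 2-hydroxy-3,5-dimethoxybenzaldehyde
Conditions: MgCl2, Et3N, (CH2O)n, MeCN, reflux; aq. HCl
Reagents that add atoms: paraformaldehyde (reacts as formaldehyde), C=O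
Why: Magnesium-mediated ortho-formylation of a phenol (Casnati–Skattebøl type) delivers formaldehyde to the only free ortho position, and a second formaldehyde oxidises the benzylic alkoxide to the aldehyde.

Step 2
Reactants: 2 2-hydroxy-3,5-dimethoxybenzaldehyde
Product: 3 2-(benzyloxy)-3,5-dimethoxybenzaldehyde
Conditions: BnBr, K2CO3, DMF, 60 °C
Reagents that add atoms: benzyl bromide, BrCc1ccccc1
Why: Williamson etherification of a salicylaldehyde phenol with a benzylic bromide under carbonate is routine and installs the placeholder for ring A.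

Step 3
Reactants: 3 2-(benzyloxy)-3,5-dimethoxybenzaldehyde
Product: 4 2-(benzyloxy)-6-bromo-3,5-dimethoxybenzaldehyde
Conditions: NBS, MeCN, 0 °C → rt, dark
Reagents that add atoms: N-bromosuccinimide, O=C1CCC(=O)N1Br
Why: Electrophilic aromatic bromination should go to C6, para to the C3 methoxy and ortho to the C5 methoxy, as it does in 3,5-dimethoxybenzaldehyde, because C4 is shielded by two methoxy groups and lies para to the formyl group.

Step 4
Reactants: 5 1,3-difluoro-5-methoxy-2-nitrobenzene; 6 3,5-dimethoxyphenol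
Product: 8 1-(3,5-dimethoxyphenoxy)-5-methoxy-2-nitro-3-(propan-2-yloxy)benzene, via fluoro nitro diaryl ether 7 (not isolated)
Conditions: K2CO3, DMF, 0 °C → rt; then NaOiPr, i-PrOH, 0 °C → rt
Reagents that add atoms: sodium propan-2-olate, CC(C)[O-].[Na+]
Why: Two sequential nucleophilic aromatic substitutions (SNAr) at the fluorides ortho to the nitro group, where the first aryloxy group lowers the reactivity of the second fluoride enough for clean mono-arylation before isopropoxide is added.

Step 5
Reactants: 8 1-(3,5-dimethoxyphenoxy)-5-methoxy-2-nitro-3-(propan-2-yloxy)benzene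
Product: 9 2-(3,5-dimethoxyphenoxy)-4-methoxy-6-(propan-2-yloxy)aniline
Conditions: H2 (1 atm), Pd/C, EtOAc, rt
Reagents that add atoms: none
Why: Catalytic hydrogenation of an aromatic nitro group is reliable here because the molecule holds no benzyl ether or halide at this stage.

Step 6
Reactants: 9 2-(3,5-dimethoxyphenoxy)-4-methoxy-6-(propan-2-yloxy)aniline
Product: 11 1-(3,5-dimethoxyphenoxy)-2-iodo-5-methoxy-3-(propan-2-yloxy)benzene, via arenediazonium tosylate 10 (not isolated)
Conditions: NaNO2, p-TsOH·H2O, KI, MeCN/H2O, 10 °C → rt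
Reagents that add atoms: potassium iodide, [K+].[I-]; for intermediate 10 only: sodium nitrite, [Na+].[O-]N=O, and 4-methylbenzenesulfonic acid, Cc1ccc(cc1)S(O)(=O)=O
Why: Diazotisation and iodide displacement (Sandmeyer-type iodination) put the halogen exactly on the carbon between the two different oxygens, a site that electrophilic halogenation could not single out.

Step 7
Reactants: 11 1-(3,5-dimethoxyphenoxy)-2-iodo-5-methoxy-3-(propan-2-yloxy)benzene
Product: 12 3,7,9-trimethoxy-1-(propan-2-yloxy)dibenzo[b,d]furan
Conditions: Pd(OAc)2 (5 mol %), PCy3·HBF4 (10 mol %), PivOH (30 mol %), K2CO3, DMA, 130 °C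
Reagents that add atoms: none
Why: Palladium-catalysed intramolecular direct arylation by concerted metalation–deprotonation closes the furan onto one of the two equivalent ortho C–H positions of the symmetric 3,5-dimethoxyphenoxy ring, so only one dibenzofuran can form and the isopropyl ether offers no competing aryl C–H.

Step 8
Reactants: 12 3,7,9-trimethoxy-1-(propan-2-yloxy)dibenzo[b,d]furan
Product: 13 3,7,9-trimethoxydibenzo[b,d]furan-1-ol
Conditions: BCl3, CH2Cl2, −78 → 0 °C; H2O
Reagents that add atoms: none
Why: Lewis acid dealkylation with BCl3 cleaves the secondary isopropyl ether through its stabilised cation much faster than the methyl ethers.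

Step 9
Reactants: 4 2-(benzyloxy)-6-bromo-3,5-dimethoxybenzaldehyde; 13 3,7,9-trimethoxydibenzo[b,d]furan-1-ol
Product: 14 2-(benzyloxy)-3,5-dimethoxy-6-[(3,7,9-trimethoxydibenzo[b,d]furan-1-yl)oxy]benzaldehyde
Conditions: CuI (20 mol %), picolinic acid (40 mol %), K3PO4, DMSO, 100 °C, argon
Reagents that add atoms: none
Why: Copper-catalysed Ullmann diaryl ether synthesis, helped by the ortho formyl group of the bromide and by a picolinate ligand suited to hindered phenols.

Step 10
Reactants: 14 2-(benzyloxy)-3,5-dimethoxy-6-[(3,7,9-trimethoxydibenzo[b,d]furan-1-yl)oxy]benzaldehyde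
Product: 16 2-(benzyloxy)-3,5-dimethoxy-6-[(3,7,9-trimethoxydibenzo[b,d]furan-1-yl)oxy]phenol, via aryl formate 15 (not isolated)
Conditions: mCPBA, NaHCO3, CH2Cl2, 0 °C → rt; then K2CO3 (cat.), MeOH, 0 °C, argon
Reagents that add atoms: 3-chloroperbenzoic acid, OOC(=O)c1cccc(Cl)c1
Why: Dakin-type Baeyer–Villiger oxidation, in which the aryl group with two ortho oxygen donors migrates to give the formate, and mild methanolysis then frees the phenol only at the point where it is needed.

Step 11
Reactants: 16 2-(benzyloxy)-3,5-dimethoxy-6-[(3,7,9-trimethoxydibenzo[b,d]furan-1-yl)oxy]phenol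
Product: 17 pentacyclic dioxin benzyl ether: ring B (carbons bearing OBn, OMe, H, OMe and the two dioxin oxygens) joined through the two dioxin oxygens to C1 and C2 of 3,7,9-trimethoxydibenzofuran, the oxygen next to the benzyloxy carbon sitting on C2
Conditions: graphite anode, Pt cathode, undivided cell, Bu4NBF4 (0.1 M), HFIP, constant current 2 mA cm−2, 2.2 F mol−1, 0.02 M, rt, argon
Reagents that add atoms: none
Why: One-electron anodic oxidation of the electron-rich aryloxyphenol in HFIP should give a radical cation whose charge is shared by the trioxygenated ring C; the ring B phenol oxygen, held ortho to the ether bridge, adds to C2, and loss of a second electron and two protons rearomatises ring C while hydrogen forms at the cathode. The closest known reaction type is anodic dehydrogenative C–O cyclisation of an electron-rich arene by a tethered oxygen nucleophile, as in the electrochemical lactonisation of biaryl-2-carboxylic acids. The 1,4-dioxin closes as a six-membered ring by O–C(sp2) bond formation, a 6-exo-trig attack counted on the C2–C3 π bond, with no spiro intermediate needed. No stereocentre is formed. The step needs site selectivity, and the substrate secures it: C2 is the only C–H within reach of a six-membered closure, because the other neighbour of C1 is the ring-fusion carbon C9b and the second flank of ring B carries a benzyl ether, not the oxidisable ring A; C2 is also ortho to two oxygenated carbons and para to C4a, where the radical cation is most electrophilic. Dilution and a charge limited to slightly more than 2 F per mole should hold back intermolecular coupling and over-oxidation of the product.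

Step 12
Reactants: 17 pentacyclic dioxin benzyl ether
Product: 18 pentacyclic dioxin phenol (17 with OH in place of OBn)
Conditions: H2 (1 atm), Pd/C, EtOAc/MeOH, rt
Reagents that add atoms: none
Why: Hydrogenolysis of a benzyl aryl ether over Pd/C leaves methyl ethers, the dioxin and the furan untouched.

Step 13
Reactants: 18 pentacyclic dioxin phenol; 19 1-iodo-3,5-dimethoxybenzene
Product: 20 heptamethyl ether of the target (18 with 3,5-dimethoxyphenoxy in place of OH)
Conditions: CuI (20 mol %), picolinic acid (40 mol %), K3PO4, DMSO, 90 °C, argon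
Reagents that add atoms: none
Why: Copper-catalysed Ullmann O-arylation of a di-ortho-substituted phenol with an unhindered aryl iodide, run without oxygen so that the electron-rich phenol is not oxidised.

Step 14
Reactants: 20 heptamethyl ether of the target
Product: 21 target heptaphenol CNP0256302.0
Conditions: BBr3 (excess), CH2Cl2, −78 °C → rt; MeOH, then H2O, argon
Reagents that add atoms: none
Why: Lewis acid ether cleavage by BBr3 (bromide attack at methyl) removes all seven methyl ethers, while the diaryl ether, dioxin and furan C–O bonds on sp2 carbon stay intact.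

Compound list
1 | 2,4-dimethoxyphenol | COc1ccc(O)c(OC)c1 | starting material
2 | 2-hydroxy-3,5-dimethoxybenzaldehyde | COc1cc(OC)cc(C=O)c1O | intermediate
3 | 2-(benzyloxy)-3,5-dimethoxybenzaldehyde | COc1cc(OC)cc(C=O)c1OCc1ccccc1 | intermediate
4 | 2-(benzyloxy)-6-bromo-3,5-dimethoxybenzaldehyde | COc1cc(OC)c(Br)c(C=O)c1OCc1ccccc1 | intermediate
5 | 1,3-difluoro-5-methoxy-2-nitrobenzene | COc1cc(F)c([N+](=O)[O-])c(F)c1 | starting material
6 | 3,5-dimethoxyphenol | COc1cc(O)cc(OC)c1 | starting material
7 | 1-(3,5-dimethoxyphenoxy)-3-fluoro-5-methoxy-2-nitrobenzene | COc1cc(F)c([N+](=O)[O-])c(Oc2cc(OC)cc(OC)c2)c1 | intermediate (not isolated)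
8 | 1-(3,5-dimethoxyphenoxy)-5-methoxy-2-nitro-3-(propan-2-yloxy)benzene | COc1cc(OC(C)C)c([N+](=O)[O-])c(Oc2cc(OC)cc(OC)c2)c1 | intermediate
9 | 2-(3,5-dimethoxyphenoxy)-4-methoxy-6-(propan-2-yloxy)aniline | COc1cc(OC(C)C)c(N)c(Oc2cc(OC)cc(OC)c2)c1 | intermediate
10 | 2-(3,5-dimethoxyphenoxy)-4-methoxy-6-(propan-2-yloxy)benzenediazonium 4-methylbenzenesulfonate | COc1cc(OC(C)C)c([N+]#N)c(Oc2cc(OC)cc(OC)c2)c1.Cc1ccc(cc1)S([O-])(=O)=O | intermediate (not isolated)
11 | 1-(3,5-dimethoxyphenoxy)-2-iodo-5-methoxy-3-(propan-2-yloxy)benzene | COc1cc(OC(C)C)c(I)c(Oc2cc(OC)cc(OC)c2)c1 | intermediate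
12 | 3,7,9-trimethoxy-1-(propan-2-yloxy)dibenzo[b,d]furan | COc1cc(OC(C)C)c2c(c1)oc1cc(OC)cc(OC)c12 | intermediate
13 | 3,7,9-trimethoxydibenzo[b,d]furan-1-ol | COc1cc(O)c2c(c1)oc1cc(OC)cc(OC)c12 | intermediate
14 | 2-(benzyloxy)-3,5-dimethoxy-6-[(3,7,9-trimethoxydibenzo[b,d]furan-1-yl)oxy]benzaldehyde | COc1cc(OC)c(Oc2cc(OC)cc3oc4cc(OC)cc(OC)c4c23)c(C=O)c1OCc1ccccc1 | intermediate
15 | 2-(benzyloxy)-3,5-dimethoxy-6-[(3,7,9-trimethoxydibenzo[b,d]furan-1-yl)oxy]phenyl formate | COc1cc(OC)c(Oc2cc(OC)cc3oc4cc(OC)cc(OC)c4c23)c(OC=O)c1OCc1ccccc1 | intermediate (not isolated)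
16 | 2-(benzyloxy)-3,5-dimethoxy-6-[(3,7,9-trimethoxydibenzo[b,d]furan-1-yl)oxy]phenol (precursor of the key step) | COc1cc(OC)c(Oc2cc(OC)cc3oc4cc(OC)cc(OC)c4c23)c(O)c1OCc1ccccc1 | intermediate
17 | pentacyclic dioxin benzyl ether, pentamethyl ether (product of the key step) | c1ccccc1COc1c(OC)cc(OC)c2c1Oc1c(OC)cc3oc4cc(OC)cc(OC)c4c3c1O2 | intermediate
18 | pentacyclic dioxin phenol, pentamethyl ether | Oc1c(OC)cc(OC)c2c1Oc1c(OC)cc3oc4cc(OC)cc(OC)c4c3c1O2 | intermediate
19 | 1-iodo-3,5-dimethoxybenzene | COc1cc(I)cc(OC)c1 | starting material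
20 | heptamethyl ether of the target | COc1cc(OC)cc(Oc2c(OC)cc(OC)c3c2Oc2c(OC)cc4oc5cc(OC)cc(OC)c5c4c2O3)c1 | intermediate
21 | CNP0256302.0, heptaphenol with 3,5-dihydroxyphenoxy ring A on the furo-fused dibenzodioxin | Oc1cc(O)cc(Oc2c(O)cc(O)c3c2Oc2c(O)cc4oc5cc(O)cc(O)c5c4c2O3)c1 | target

Total step count: 14 steps. Longest linear sequence: 11 steps (steps 4 to 14); the ring B branch (steps 1 to 3) joins at step 9.

Steps most likely to fail

Step 11. The pentaoxygenated phenol may be oxidised on to a quinone, or radical cations may couple between molecules through the free para position of ring B, before the oxygen closes onto C2. The fallback makes the same O–C2 bond without oxidation, by intramolecular Ullmann etherification of a ring C bromide. It sets out from 13: ortho-selective bromination (NBS, catalytic i-Pr2NH, CH2Cl2, 0 °C) should give 2-bromo-3,7,9-trimethoxydibenzo[b,d]furan-1-ol F1. Coupling of F1 with 4 under the conditions of step 9 should give 2-(benzyloxy)-6-[(2-bromo-3,7,9-trimethoxydibenzo[b,d]furan-1-yl)oxy]-3,5-dimethoxybenzaldehyde F2, since the formyl-activated bromide of 4 should react before the electron-rich bromide of F1. Dakin oxidation as in step 10 would pass through 2-(benzyloxy)-6-[(2-bromo-3,7,9-trimethoxydibenzo[b,d]furan-1-yl)oxy]-3,5-dimethoxyphenyl formate F3 to 2-(benzyloxy)-6-[(2-bromo-3,7,9-trimethoxydibenzo[b,d]furan-1-yl)oxy]-3,5-dimethoxyphenol F4. Heating F4 with CuI, N,N-dimethylglycine and Cs2CO3 in dioxane at 100 °C should close the dioxin and rejoin the route at 17.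

Step 9. Oxidative addition into the di-ortho-substituted, electron-rich bromide may be too slow, so that hydrodebromination and catalyst decay outrun coupling with the hindered phenoxide. The fallback replaces copper catalysis by an uncatalysed SNAr on a fluoride activated by the ortho formyl group. It sets out from 3: electrophilic fluorination (Selectfluor, MeCN, rt) should give 2-(benzyloxy)-6-fluoro-3,5-dimethoxybenzaldehyde F5, and heating F5 with 13 and Cs2CO3 in DMSO at 110 °C should give 14, where the route is rejoined.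

Step 6. Nitrous acid may oxidise the trioxygenated aniline, or the diazonium ion may couple with the nucleophilic dimethoxyphenoxy ring, before iodide displaces nitrogen. The fallback avoids nitrogen altogether and activates ring C through a formyl group that is later turned into a triflate. It sets out from 6:
- SNAr with purchased 2,6-difluoro-4-methoxybenzaldehyde F6 (K2CO3, DMF, 70 °C) should give 2-(3,5-dimethoxyphenoxy)-6-fluoro-4-methoxybenzaldehyde F7.
- A second SNAr (NaOiPr, THF, 0 °C → rt) should give 2-(3,5-dimethoxyphenoxy)-4-methoxy-6-(propan-2-yloxy)benzaldehyde F8.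
- Dakin oxidation (mCPBA, then K2CO3, MeOH) would pass through 2-(3,5-dimethoxyphenoxy)-4-methoxy-6-(propan-2-yloxy)phenyl formate F9 to 2-(3,5-dimethoxyphenoxy)-4-methoxy-6-(propan-2-yloxy)phenol F10.
- Tf2O and pyridine in CH2Cl2 should give 2-(3,5-dimethoxyphenoxy)-4-methoxy-6-(propan-2-yloxy)phenyl trifluoromethanesulfonate F11.
- Direct arylation of F11 under the conditions of step 7 should give 12, where the route is rejoined.

Further compounds
F1 | step 11 | 2-bromo-3,7,9-trimethoxydibenzo[b,d]furan-1-ol | COc1cc2oc3cc(OC)cc(OC)c3c2c(O)c1Br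
F2 | step 11 | 2-(benzyloxy)-6-[(2-bromo-3,7,9-trimethoxydibenzo[b,d]furan-1-yl)oxy]-3,5-dimethoxybenzaldehyde | COc1cc(OC)c(Oc2c(Br)c(OC)cc3oc4cc(OC)cc(OC)c4c23)c(C=O)c1OCc1ccccc1
F3 | step 11 | 2-(benzyloxy)-6-[(2-bromo-3,7,9-trimethoxydibenzo[b,d]furan-1-yl)oxy]-3,5-dimethoxyphenyl formate | COc1cc(OC)c(Oc2c(Br)c(OC)cc3oc4cc(OC)cc(OC)c4c23)c(OC=O)c1OCc1ccccc1
F4 | step 11 | 2-(benzyloxy)-6-[(2-bromo-3,7,9-trimethoxydibenzo[b,d]furan-1-yl)oxy]-3,5-dimethoxyphenol | COc1cc(OC)c(Oc2c(Br)c(OC)cc3oc4cc(OC)cc(OC)c4c23)c(O)c1OCc1ccccc1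
F5 | step 9 | 2-(benzyloxy)-6-fluoro-3,5-dimethoxybenzaldehyde | COc1cc(OC)c(F)c(C=O)c1OCc1ccccc1
F6 | step 6 | 2,6-difluoro-4-methoxybenzaldehyde | COc1cc(F)c(C=O)c(F)c1
F7 | step 6 | 2-(3,5-dimethoxyphenoxy)-6-fluoro-4-methoxybenzaldehyde | COc1cc(F)c(C=O)c(Oc2cc(OC)cc(OC)c2)c1
F8 | step 6 | 2-(3,5-dimethoxyphenoxy)-4-methoxy-6-(propan-2-yloxy)benzaldehyde | COc1cc(OC(C)C)c(C=O)c(Oc2cc(OC)cc(OC)c2)c1
F9 | step 6 | 2-(3,5-dimethoxyphenoxy)-4-methoxy-6-(propan-2-yloxy)phenyl formate | COc1cc(OC(C)C)c(OC=O)c(Oc2cc(OC)cc(OC)c2)c1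
F10 | step 6 | 2-(3,5-dimethoxyphenoxy)-4-methoxy-6-(propan-2-yloxy)phenol | COc1cc(OC(C)C)c(O)c(Oc2cc(OC)cc(OC)c2)c1
F11 | step 6 | 2-(3,5-dimethoxyphenoxy)-4-methoxy-6-(propan-2-yloxy)phenyl trifluoromethanesulfonate | COc1cc(OC(C)C)c(OS(=O)(=O)C(F)(F)F)c(Oc2cc(OC)cc(OC)c2)c1
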